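**Retrosynthetic overview**

1. Target 36 ⇐ hydrolysis of two aryl triflates and cleavage of six methyl ethers ⇐ heptacycle 34 ⇐ acid-mediated Friedel–Crafts closure of the seven-membered ring (C7 of ring A to the benzylic carbon bearing the 2,4-dioxygenated aryl group) in stilbene 33 ⇐ Suzuki–Miyaura coupling of aryl chloride 28 with alkenylboronate 32.
2. 28 ⇐ insertion of 3-chloro-5-methoxybenzyne 27 into the benzylic C–O bond of oxirane 20, which builds the second dihydrobenzofuran (benzene ring B); 20 ⇐ Horner–Wadsworth–Emmons olefination and Shi epoxidation of aldehyde 15.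
3. 15 ⇐ key step: insertion of aryne 13 (from o-silylaryl triflate 9) into the benzylic C–O bond of (2R,3R)-oxirane 12, the Shi epoxide of pterostilbene triflate; this makes the O1–C7a and C3a–C3 bonds of the first dihydrobenzofuran (the one carrying the 3,5-dihydroxyphenyl group) on the central benzene ring A.
4. Enabling feature: in ring A, C3a lies between the two oxygen-bearing carbons C4 (OH) and C7a (O1), so it is C2 of a resorcinol. A silyl group on C3a and a triflate in place of the C7a oxygen give a 3-methoxyaryne that takes oxygen at C7a and carbon at C3a. The O1–C2–C3 unit with its two aryl groups is a stilbene oxide, and a triflate on its 4-oxyphenyl ring decides which C–O bond breaks.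
5. Ring order: dihydrofuran on ring A (step 7), dihydrofuran on ring B (step 15), cycloheptadiene (step 18). The four dihydrofuran stereocentres come from two catalyst-controlled Shi epoxidations, the fifth from substrate control in step 18.

Key step: step 7

Remark: the methine carbon of the seven-membered ring is taken to have the configuration that acid-mediated Friedel–Crafts closure delivers (aryl group anti to the neighbouring dihydrofuran carbon, as in ampelopsin B-type cycloheptadienes), and compounds 1, 10, 16, 21, 29 and 30 are taken to be commercial.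

**Route**

Step 1
Reactants: 1 3-hydroxy-5-methoxybenzaldehyde
Product: 2 3-(1,3-dioxolan-2-yl)-5-methoxyphenol
Conditions: ethylene glycol, PPTS (cat.), toluene, Dean–Stark, reflux
Reagents that add atoms: ethylene glycol, OCCO
Why: Acid-catalysed acetalisation with azeotropic removal of water masks the aldehyde against the organolithium of step 3.

Step 2
Reactants: 2 3-(1,3-dioxolan-2-yl)-5-methoxyphenol
Product: 3 3-(1,3-dioxolan-2-yl)-5-methoxyphenyl N-(propan-2-yl)carbamate
Conditions: i-PrNCO, Et3N (cat.), CH2Cl2, rt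
Reagents that add atoms: isopropyl isocyanate, CC(C)N=C=O
Why: Base-catalysed addition of the phenol to the isocyanate gives a secondary carbamate that directs ortho-metalation and can later be removed under mild base.

Step 3
Reactants: 3 3-(1,3-dioxolan-2-yl)-5-methoxyphenyl N-(propan-2-yl)carbamate
Product: 7 5-(1,3-dioxolan-2-yl)-3-methoxy-2-(trimethylsilyl)phenyl N-(propan-2-yl)carbamate, via N-silyl carbamate 4 (not isolated), via aryllithium 5 (not isolated), via C-silyl N-silyl carbamate 6 (not isolated)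
Conditions: TBSOTf, TMEDA, Et2O, 0 °C to rt; n-BuLi, TMEDA, −78 °C; TMSCl, −78 °C to rt; aq. NH4Cl
Reagents that add atoms: chlorotrimethylsilane, C[Si](C)(C)Cl
Why: Carbamate-directed ortho-metalation (the N–H is silylated in the flask) removes the proton between the carbamate oxygen and the methoxy group, the position activated by both, and the aryllithium is silylated before the N–Si bond is hydrolysed on work-up.

Step 4
Reactants: 7 5-(1,3-dioxolan-2-yl)-3-methoxy-2-(trimethylsilyl)phenyl N-(propan-2-yl)carbamate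
Product: 9 5-(1,3-dioxolan-2-yl)-3-methoxy-2-(trimethylsilyl)phenyl trifluoromethanesulfonate, via silylphenol 8 (not isolated)
Conditions: DBU, Et2NH, MeCN, 40 °C; then PhNTf2, rt
Reagents that add atoms: N-phenylbis(trifluoromethanesulfonimide), O=S(=O)(N(c1ccccc1)S(=O)(=O)C(F)(F)F)C(F)(F)F
Why: Base-induced loss of isopropyl isocyanate (trapped by diethylamine as the urea) frees the hindered phenoxide, which is triflated in the same flask to give an o-silylaryl triflate, a fluoride-triggered aryne precursor.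

Step 5
Reactants: 10 pterostilbene
Product: 11 4-[(E)-2-(3,5-dimethoxyphenyl)ethenyl]phenyl trifluoromethanesulfonate
Conditions: Tf2O, pyridine, CH2Cl2, 0 °C
Reagents that add atoms: trifluoromethanesulfonic anhydride, O=S(=O)(OS(=O)(=O)C(F)(F)F)C(F)(F)F
Why: O-sulfonylation protects the phenol and makes the 4-oxyphenyl ring electron-poor, which later decides which C–O bond of the oxirane breaks.

Step 6
Reactants: 11 4-[(E)-2-(3,5-dimethoxyphenyl)ethenyl]phenyl trifluoromethanesulfonate
Product: 12 4-[(2R,3R)-3-(3,5-dimethoxyphenyl)oxiran-2-yl]phenyl trifluoromethanesulfonate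
Conditions: D-fructose-derived Shi ketone (cat.), Oxone (2KHSO5·KHSO4·K2SO4), K2CO3, n-Bu4NHSO4, MeCN–DMM–aq. buffer (pH 10.5), 0 °C
Reagents that add atoms: Oxone (potassium peroxymonosulfate), OOS(=O)(=O)[O-].[K+]
Why: Shi asymmetric epoxidation of an (E)-stilbene, in which the chiral dioxirane transfers oxygen through a spiro transition state to the face that gives the (R,R)-oxirane, so both stereocentres are set by the catalyst.

Step 7
Reactants: 9 5-(1,3-dioxolan-2-yl)-3-methoxy-2-(trimethylsilyl)phenyl trifluoromethanesulfonate; 12 4-[(2R,3R)-3-(3,5-dimethoxyphenyl)oxiran-2-yl]phenyl trifluoromethanesulfonate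
Product: 14 4-[(2S,3S)-3-(3,5-dimethoxyphenyl)-6-(1,3-dioxolan-2-yl)-4-methoxy-2,3-dihydro-1-benzofuran-2-yl]phenyl trifluoromethanesulfonate, via aryne 13 (not isolated)
Conditions: CsF (3 equiv), 12 (2.5 equiv), MeCN–toluene (1:3), 50 °C
Reagents that add atoms: none
Why: Proposed new method: Fluoride removes the silyl group of 9 with loss of triflate to give aryne 13, the oxirane oxygen of 12 adds to the aryne carbon meta to the methoxy group, and the resulting aryl-oxonium/aryl-anion zwitterion opens at a benzylic C–O bond so that the benzylic cation collapses onto the neighbouring aryl carbanion, which makes O1–C7a and C3a–C3 in one operation. The closest known reaction type is the fluoride-triggered insertion of arynes into the benzylic C–O bond of styrene oxide, which gives dihydrobenzofurans, together with the ring-opening couplings of cyclic ethers that run through aryl-oxonium zwitterions. The furan ring closes by intramolecular anion–cation recombination through a five-membered transition state, formally a shift of the benzylic carbon from oxygen to the ortho carbon that expands the oxirane by two atoms. C2 keeps the configuration of the oxirane because its C–O bond is never broken, and C3 is set trans to the C2 aryl group because the carbanion captures the cation on the face from which the oxygen leaves, which is also the less hindered face. Two regioselectivities are needed: the aryne must take oxygen at the carbon remote from the methoxy group, which the inductive distortion of a 3-methoxyaryne secures, and the oxirane must open at the carbon bearing the 3,5-dimethoxyphenyl ring, which the electron-poor 4-triflyloxyphenyl ring on the other carbon secures.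

Step 8
Reactants: 14 4-[(2S,3S)-3-(3,5-dimethoxyphenyl)-6-(1,3-dioxolan-2-yl)-4-methoxy-2,3-dihydro-1-benzofuran-2-yl]phenyl trifluoromethanesulfonate
Product: 15 4-[(2S,3S)-3-(3,5-dimethoxyphenyl)-6-formyl-4-methoxy-2,3-dihydro-1-benzofuran-2-yl]phenyl trifluoromethanesulfonate
Conditions: 1 M HCl, THF, rt
Reagents that add atoms: water, O
Why: Acid hydrolysis of the dioxolane, during which the benzylic C2–O bond of the dihydrobenzofuran should not ionise because its aryl group carries the triflate.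

Step 9
Reactants: 16 diethyl [(4-hydroxyphenyl)methyl]phosphonate
Product: 17 diethyl {[4-(trifluoromethanesulfonyloxy)phenyl]methyl}phosphonate
Conditions: Tf2O, pyridine, CH2Cl2, 0 °C
Reagents that add atoms: trifluoromethanesulfonic anhydride, O=S(=O)(OS(=O)(=O)C(F)(F)F)C(F)(F)F
Why: O-sulfonylation of the phenol installs the same deactivating protecting group on the second 4-oxyphenyl ring.

Step 10
Reactants: 15 4-[(2S,3S)-3-(3,5-dimethoxyphenyl)-6-formyl-4-methoxy-2,3-dihydro-1-benzofuran-2-yl]phenyl trifluoromethanesulfonate; 17 diethyl {[4-(trifluoromethanesulfonyloxy)phenyl]methyl}phosphonate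
Product: 19 4-[(E)-2-{(2S,3S)-3-(3,5-dimethoxyphenyl)-4-methoxy-2-[4-(trifluoromethanesulfonyloxy)phenyl]-2,3-dihydro-1-benzofuran-6-yl}ethenyl]phenyl trifluoromethanesulfonate, via sodium phosphonate carbanion 18 (not isolated)
Conditions: NaH, THF, 0 °C; then 15, 0 °C to rt
Reagents that add atoms: none
Why: Horner–Wadsworth–Emmons olefination of an aryl aldehyde with a benzylic phosphonate anion should give the (E)-stilbene through the reversibly formed anti adduct.

Step 11
Reactants: 19 4-[(E)-2-{(2S,3S)-3-(3,5-dimethoxyphenyl)-4-methoxy-2-[4-(trifluoromethanesulfonyloxy)phenyl]-2,3-dihydro-1-benzofuran-6-yl}ethenyl]phenyl trifluoromethanesulfonate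
Product: 20 4-[(2R,3R)-3-{(2S,3S)-3-(3,5-dimethoxyphenyl)-4-methoxy-2-[4-(trifluoromethanesulfonyloxy)phenyl]-2,3-dihydro-1-benzofuran-6-yl}oxiran-2-yl]phenyl trifluoromethanesulfonate
Conditions: D-fructose-derived Shi ketone (cat.), Oxone (2KHSO5·KHSO4·K2SO4), K2CO3, n-Bu4NHSO4, MeCN–DMM–aq. buffer (pH 10.5), 0 °C
Reagents that add atoms: Oxone (potassium peroxymonosulfate), OOS(=O)(=O)[O-].[K+]
Why: Shi asymmetric epoxidation of the (E)-stilbene, in which the catalyst and not the remote dihydrobenzofuran stereocentres controls the face, so the (R,R)-oxirane should form as in step 6.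

Step 12
Reactants: 21 2-chloro-4-methoxyphenol
Product: 22 2-bromo-6-chloro-4-methoxyphenol
Conditions: NBS, i-Pr2NH (cat.), CH2Cl2, 0 °C
Reagents that add atoms: N-bromosuccinimide, O=C1CCC(=O)N1Br
Why: Amine-catalysed electrophilic bromination goes to the only free position ortho to the hydroxyl group.

Step 13
Reactants: 22 2-bromo-6-chloro-4-methoxyphenol
Product: 23 (2-bromo-6-chloro-4-methoxyphenoxy)trimethylsilane
Conditions: HMDS, THF, 70 °C; concentrate
Reagents that add atoms: hexamethyldisilazane, C[Si](C)(C)N[Si](C)(C)C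
Why: O-silylation of the phenol with ammonia as the only by-product prepares the silyl group that migrates to carbon in step 14.

Step 14
Reactants: 23 (2-bromo-6-chloro-4-methoxyphenoxy)trimethylsilane
Product: 26 2-chloro-4-methoxy-6-(trimethylsilyl)phenyl trifluoromethanesulfonate, via aryllithium 24 (not isolated), via lithium phenoxide 25 (not isolated)
Conditions: n-BuLi, THF, −78 °C; then Tf2O, −78 °C to rt
Reagents that add atoms: trifluoromethanesulfonic anhydride, O=S(=O)(OS(=O)(=O)C(F)(F)F)C(F)(F)F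
Why: Bromine–lithium exchange, which is faster than any reaction at the C–Cl bond, is followed by a retro-Brook shift of silicon from oxygen to carbon, and the resulting phenoxide is triflated to give the o-silylaryl triflate.

Step 15
Reactants: 20 4-[(2R,3R)-3-{(2S,3S)-3-(3,5-dimethoxyphenyl)-4-methoxy-2-[4-(trifluoromethanesulfonyloxy)phenyl]-2,3-dihydro-1-benzofuran-6-yl}oxiran-2-yl]phenyl trifluoromethanesulfonate; 26 2-chloro-4-methoxy-6-(trimethylsilyl)phenyl trifluoromethanesulfonate
Product: 28 4-[(2S,3S)-4-chloro-3-{(2S,3S)-3-(3,5-dimethoxyphenyl)-4-methoxy-2-[4-(trifluoromethanesulfonyloxy)phenyl]-2,3-dihydro-1-benzofuran-6-yl}-6-methoxy-2,3-dihydro-1-benzofuran-2-yl]phenyl trifluoromethanesulfonate, via aryne 27 (not isolated)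
Conditions: CsF (6 equiv), 26 (3 equiv, added in portions), MeCN–toluene (1:3), 50 °C
Reagents that add atoms: none
Why: Proposed new method: as in step 7, the oxirane oxygen of 20 adds to aryne 27 at the carbon remote from chlorine (the inductive distortion of a 3-haloaryne), the aryl-oxonium zwitterion opens at the benzylic carbon bearing the benzofuranyl group (its para-alkyl substituent stabilises the cation, whereas the other carbon bears the electron-poor 4-triflyloxyphenyl ring) and the cation recombines with the ortho carbanion on the face the oxygen leaves, so that C2 keeps the oxirane configuration and C3 is set trans to it; the closest known reaction type is the fluoride-triggered insertion of arynes into the benzylic C–O bond of styrene oxide, and chlorine is chosen over bromine because an ortho-chloro aryl anion loses halide more slowly.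

Step 16
Reactants: 29 2,4-dimethoxybenzaldehyde; 30 2,2'-methylenebis(4,4,5,5-tetramethyl-1,3,2-dioxaborolane)
Product: 32 2-[(E)-2-(2,4-dimethoxyphenyl)ethenyl]-4,4,5,5-tetramethyl-1,3,2-dioxaborolane, via lithiated diborylmethane 31 (not isolated)
Conditions: LiTMP (lithium 2,2,6,6-tetramethylpiperidide), THF, 0 °C; then 29, −78 °C to rt
Reagents that add atoms: none
Why: Boron–Wittig olefination, in which the diboryl carbanion adds to the aldehyde and syn elimination of the boron oxide should give the (E)-alkenylboronate.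

Step 17
Reactants: 28 4-[(2S,3S)-4-chloro-3-{(2S,3S)-3-(3,5-dimethoxyphenyl)-4-methoxy-2-[4-(trifluoromethanesulfonyloxy)phenyl]-2,3-dihydro-1-benzofuran-6-yl}-6-methoxy-2,3-dihydro-1-benzofuran-2-yl]phenyl trifluoromethanesulfonate; 32 2-[(E)-2-(2,4-dimethoxyphenyl)ethenyl]-4,4,5,5-tetramethyl-1,3,2-dioxaborolane
Product: 33 4-[(2S,3S)-4-[(E)-2-(2,4-dimethoxyphenyl)ethenyl]-3-{(2S,3S)-3-(3,5-dimethoxyphenyl)-4-methoxy-2-[4-(trifluoromethanesulfonyloxy)phenyl]-2,3-dihydro-1-benzofuran-6-yl}-6-methoxy-2,3-dihydro-1-benzofuran-2-yl]phenyl trifluoromethanesulfonate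
Conditions: Pd2(dba)3, [HP(t-Bu)3]BF4, K3PO4, 1,4-dioxane–H2O, 80 °C
Reagents that add atoms: none
Why: Suzuki–Miyaura coupling with a palladium catalyst carrying one bulky trialkylphosphine, which adds to aryl chlorides in preference to aryl triflates, so only the C–Cl bond should react and the alkene geometry of the boronate is kept.

Step 18
Reactants: 33 4-[(2S,3S)-4-[(E)-2-(2,4-dimethoxyphenyl)ethenyl]-3-{(2S,3S)-3-(3,5-dimethoxyphenyl)-4-methoxy-2-[4-(trifluoromethanesulfonyloxy)phenyl]-2,3-dihydro-1-benzofuran-6-yl}-6-methoxy-2,3-dihydro-1-benzofuran-2-yl]phenyl trifluoromethanesulfonate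
Product: 34 heptacyclic hexamethyl ether bis(triflate) of the target (six phenols as methyl ethers and both 4-hydroxyphenyl groups as triflates; all five stereocentres S)
Conditions: TfOH (1.2 equiv), CH2Cl2–HFIP (4:1), 0.005 M, −20 °C to rt
Reagents that add atoms: none
Why: Protonation of the stilbene at the carbon next to ring B gives a cation stabilised by the 2,4-dimethoxyphenyl group, which is captured in a seven-membered Friedel–Crafts closure by C7 of ring A (para to the C4 methoxy group and not flanked by its methyl group, unlike C5), with the aryl group ending anti to the neighbouring dihydrofuran carbon as in the acid-mediated formation of ampelopsin B-type cycloheptadienes, while the triflates keep both benzylic C–O bonds from ionising.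

Step 19
Reactants: 34 heptacyclic hexamethyl ether bis(triflate) of the target
Product: 35 bis(triflate) of the target (both 4-hydroxyphenyl groups as triflates; six free phenols; all five stereocentres S)
Conditions: BBr3, CH2Cl2, −78 °C to rt; then MeOH, H2O
Reagents that add atoms: none
Why: Lewis acid cleavage of the six aryl methyl ethers, in which the aryl triflates are inert to BBr3 and keep C2 of each dihydrofuran from ionising, so no stereocentre should be scrambled.

Step 20
Reactants: 35 bis(triflate) of the target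
Product: 36 CNP0154774.1 (all five stereocentres S)
Conditions: Et4NOH (aq.), 1,4-dioxane, rt, argon; then aq. NH4Cl
Reagents that add atoms: none
Why: Hydroxide attacks sulfur of the aryl triflates and frees the last two phenols without breaking any C–O or C–C bond of the skeleton.

**Compound list**

1 | 3-hydroxy-5-methoxybenzaldehyde | O=Cc1cc(O)cc(OC)c1 | starting material
2 | 3-(1,3-dioxolan-2-yl)-5-methoxyphenol | Oc1cc(OC)cc(c1)C1OCCO1 | intermediate
3 | 3-(1,3-dioxolan-2-yl)-5-methoxyphenyl N-(propan-2-yl)carbamate | CC(C)NC(=O)Oc1cc(OC)cc(c1)C1OCCO1 | intermediate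
4 | 3-(1,3-dioxolan-2-yl)-5-methoxyphenyl N-[tert-butyl(dimethyl)silyl]-N-(propan-2-yl)carbamate | CC(C)N([Si](C)(C)C(C)(C)C)C(=O)Oc1cc(OC)cc(c1)C1OCCO1 | intermediate
5 | 2-lithio derivative of 4 (lithium between the carbamate oxygen and the methoxy group) | CC(C)N([Si](C)(C)C(C)(C)C)C(=O)Oc1cc(cc(OC)c1[Li])C1OCCO1 | intermediate
6 | 5-(1,3-dioxolan-2-yl)-3-methoxy-2-(trimethylsilyl)phenyl N-[tert-butyl(dimethyl)silyl]-N-(propan-2-yl)carbamate | CC(C)N([Si](C)(C)C(C)(C)C)C(=O)Oc1cc(cc(OC)c1[Si](C)(C)C)C1OCCO1 | intermediate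
7 | 5-(1,3-dioxolan-2-yl)-3-methoxy-2-(trimethylsilyl)phenyl N-(propan-2-yl)carbamate | CC(C)NC(=O)Oc1cc(cc(OC)c1[Si](C)(C)C)C1OCCO1 | intermediate
8 | 5-(1,3-dioxolan-2-yl)-3-methoxy-2-(trimethylsilyl)phenol | Oc1cc(cc(OC)c1[Si](C)(C)C)C1OCCO1 | intermediate
9 | 5-(1,3-dioxolan-2-yl)-3-methoxy-2-(trimethylsilyl)phenyl trifluoromethanesulfonate | FC(F)(F)S(=O)(=O)Oc1cc(cc(OC)c1[Si](C)(C)C)C1OCCO1 | intermediate
10 | pterostilbene, 4-[(E)-2-(3,5-dimethoxyphenyl)ethenyl]phenol | COc1cc(/C=C/c2ccc(O)cc2)cc(OC)c1 | starting material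
11 | 4-[(E)-2-(3,5-dimethoxyphenyl)ethenyl]phenyl trifluoromethanesulfonate | COc1cc(/C=C/c2ccc(OS(=O)(=O)C(F)(F)F)cc2)cc(OC)c1 | intermediate
12 | 4-[(2R,3R)-3-(3,5-dimethoxyphenyl)oxiran-2-yl]phenyl trifluoromethanesulfonate | FC(F)(F)S(=O)(=O)Oc1ccc([C@H]2O[C@@H]2c2cc(OC)cc(OC)c2)cc1 | intermediate
13 | 5-(1,3-dioxolan-2-yl)-3-methoxybenzyne | COC1=CC(C2OCCO2)=CC#C1 | intermediate
14 | 4-[(2S,3S)-3-(3,5-dimethoxyphenyl)-6-(1,3-dioxolan-2-yl)-4-methoxy-2,3-dihydro-1-benzofuran-2-yl]phenyl trifluoromethanesulfonate | FC(F)(F)S(=O)(=O)Oc1ccc([C@H]2Oc3cc(cc(OC)c3[C@@H]2c2cc(OC)cc(OC)c2)C2OCCO2)cc1 | intermediate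
15 | 4-[(2S,3S)-3-(3,5-dimethoxyphenyl)-6-formyl-4-methoxy-2,3-dihydro-1-benzofuran-2-yl]phenyl trifluoromethanesulfonate | FC(F)(F)S(=O)(=O)Oc1ccc([C@H]2Oc3cc(cc(OC)c3[C@@H]2c2cc(OC)cc(OC)c2)C=O)cc1 | intermediate
16 | diethyl [(4-hydroxyphenyl)methyl]phosphonate | CCOP(=O)(Cc1ccc(O)cc1)OCC | starting material
17 | diethyl {[4-(trifluoromethanesulfonyloxy)phenyl]methyl}phosphonate | CCOP(=O)(Cc1ccc(OS(=O)(=O)C(F)(F)F)cc1)OCC | intermediate
18 | sodium salt of the benzylic carbanion of 17 | CCOP(=O)([CH-]c1ccc(OS(=O)(=O)C(F)(F)F)cc1)OCC.[Na+] | intermediate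
19 | 4-[(E)-2-{(2S,3S)-3-(3,5-dimethoxyphenyl)-4-methoxy-2-[4-(trifluoromethanesulfonyloxy)phenyl]-2,3-dihydro-1-benzofuran-6-yl}ethenyl]phenyl trifluoromethanesulfonate | FC(F)(F)S(=O)(=O)Oc1ccc([C@H]2Oc3cc(cc(OC)c3[C@@H]2c2cc(OC)cc(OC)c2)/C=C/c2ccc(OS(=O)(=O)C(F)(F)F)cc2)cc1 | intermediate
20 | 4-[(2R,3R)-3-{(2S,3S)-3-(3,5-dimethoxyphenyl)-4-methoxy-2-[4-(trifluoromethanesulfonyloxy)phenyl]-2,3-dihydro-1-benzofuran-6-yl}oxiran-2-yl]phenyl trifluoromethanesulfonate | FC(F)(F)S(=O)(=O)Oc1ccc([C@H]2Oc3cc(cc(OC)c3[C@@H]2c2cc(OC)cc(OC)c2)[C@H]2O[C@@H]2c2ccc(OS(=O)(=O)C(F)(F)F)cc2)cc1 | intermediate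
21 | 2-chloro-4-methoxyphenol | COc1ccc(O)c(Cl)c1 | starting material
22 | 2-bromo-6-chloro-4-methoxyphenol | COc1cc(Cl)c(O)c(Br)c1 | intermediate
23 | (2-bromo-6-chloro-4-methoxyphenoxy)trimethylsilane | COc1cc(Cl)c(O[Si](C)(C)C)c(Br)c1 | intermediate
24 | [3-chloro-5-methoxy-2-(trimethylsilyloxy)phenyl]lithium | COc1cc(Cl)c(O[Si](C)(C)C)c([Li])c1 | intermediate
25 | lithium 2-chloro-4-methoxy-6-(trimethylsilyl)phenoxide | COc1cc(Cl)c([O-])c(c1)[Si](C)(C)C.[Li+] | intermediate
26 | 2-chloro-4-methoxy-6-(trimethylsilyl)phenyl trifluoromethanesulfonate | COc1cc(Cl)c(OS(=O)(=O)C(F)(F)F)c(c1)[Si](C)(C)C | intermediate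
27 | 3-chloro-5-methoxybenzyne | COC1=CC#CC(Cl)=C1 | intermediate
28 | 4-[(2S,3S)-4-chloro-3-{(2S,3S)-3-(3,5-dimethoxyphenyl)-4-methoxy-2-[4-(trifluoromethanesulfonyloxy)phenyl]-2,3-dihydro-1-benzofuran-6-yl}-6-methoxy-2,3-dihydro-1-benzofuran-2-yl]phenyl trifluoromethanesulfonate | FC(F)(F)S(=O)(=O)Oc1ccc([C@H]2Oc3cc(cc(OC)c3[C@@H]2c2cc(OC)cc(OC)c2)[C@H]2c3c(cc(OC)cc3O[C@@H]2c2ccc(OS(=O)(=O)C(F)(F)F)cc2)Cl)cc1 | intermediate
29 | 2,4-dimethoxybenzaldehyde | COc1ccc(C=O)c(OC)c1 | starting material
30 | 2,2'-methylenebis(4,4,5,5-tetramethyl-1,3,2-dioxaborolane) | CC1(C)OB(CB2OC(C)(C)C(C)(C)O2)OC1(C)C | starting material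
31 | [bis(4,4,5,5-tetramethyl-1,3,2-dioxaborolan-2-yl)methyl]lithium | [Li]C(B1OC(C)(C)C(C)(C)O1)B1OC(C)(C)C(C)(C)O1 | intermediate
32 | 2-[(E)-2-(2,4-dimethoxyphenyl)ethenyl]-4,4,5,5-tetramethyl-1,3,2-dioxaborolane | COc1ccc(/C=C/B2OC(C)(C)C(C)(C)O2)c(OC)c1 | intermediate
33 | 4-[(2S,3S)-4-[(E)-2-(2,4-dimethoxyphenyl)ethenyl]-3-{(2S,3S)-3-(3,5-dimethoxyphenyl)-4-methoxy-2-[4-(trifluoromethanesulfonyloxy)phenyl]-2,3-dihydro-1-benzofuran-6-yl}-6-methoxy-2,3-dihydro-1-benzofuran-2-yl]phenyl trifluoromethanesulfonate | FC(F)(F)S(=O)(=O)Oc1ccc([C@H]2Oc3cc(cc(OC)c3[C@@H]2c2cc(OC)cc(OC)c2)[C@H]2c3c(cc(OC)cc3O[C@@H]2c2ccc(OS(=O)(=O)C(F)(F)F)cc2)/C=C/c2ccc(OC)cc2OC)cc1 | intermediate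
34 | heptacyclic hexamethyl ether bis(triflate) of the target (methyl ethers on the 3,5-dioxyphenyl ring, ring A, ring B and the 2,4-dioxyphenyl ring; triflates on both 4-oxyphenyl rings; all five stereocentres S) | FC(F)(F)S(=O)(=O)Oc1ccc([C@H]2Oc3c4c(cc(OC)c3[C@@H]2c2cc(OC)cc(OC)c2)[C@H]2c3c(cc(OC)cc3O[C@@H]2c2ccc(OS(=O)(=O)C(F)(F)F)cc2)C[C@H]4c2ccc(OC)cc2OC)cc1 | intermediate
35 | bis(triflate) of the target (triflates on both 4-oxyphenyl rings; six free phenols; all five stereocentres S) | FC(F)(F)S(=O)(=O)Oc1ccc([C@H]2Oc3c4c(cc(O)c3[C@@H]2c2cc(O)cc(O)c2)[C@H]2c3c(cc(O)cc3O[C@@H]2c2ccc(OS(=O)(=O)C(F)(F)F)cc2)C[C@H]4c2ccc(O)cc2O)cc1 | intermediate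
36 | CNP0154774.1 (all five stereocentres S) | Oc1ccc([C@H]2Oc3c4c(cc(O)c3[C@@H]2c2cc(O)cc(O)c2)[C@H]2c3c(cc(O)cc3O[C@@H]2c2ccc(O)cc2)C[C@H]4c2ccc(O)cc2O)cc1 | target

**Step count**

Total: 20 steps. Longest linear sequence: 13 steps (1, 2, 3, 4, 7, 8, 10, 11, 15, 17, 18, 19, 20).

**Steps most likely to fail**

1. Step 7 (Proposed new method). The oxirane oxygen is a weak nucleophile, so the aryne may be lost to oligomerisation or to capture by fluoride or solvent; the oxirane may also open at the wrong carbon. Fallback with known reactions, setting out from 2 and coming back at 15: phenol 2 is protected (MOMCl, i-Pr2NEt) as 2-[3-methoxy-5-(methoxymethoxy)phenyl]-1,3-dioxolane F1. Directed ortho-lithiation (n-BuLi, THF, 0 °C) between the two oxygens gives the aryllithium F2. Under BF3·OEt2 at −78 °C this opens the enantiomeric oxirane 4-[(2S,3S)-3-(3,5-dimethoxyphenyl)oxiran-2-yl]phenyl trifluoromethanesulfonate F3 (made from 11 with the enantiomeric Shi ketone) with inversion at the carbon bearing the dimethoxyphenyl ring, giving alcohol 4-[(1R,2S)-2-(3,5-dimethoxyphenyl)-2-[4-(1,3-dioxolan-2-yl)-2-methoxy-6-(methoxymethoxy)phenyl]-1-hydroxyethyl]phenyl trifluoromethanesulfonate F4. Aqueous HCl in THF removes the methoxymethyl group and the dioxolane to give 4-[(1R,2S)-2-(3,5-dimethoxyphenyl)-2-(4-formyl-2-hydroxy-6-methoxyphenyl)-1-hydroxyethyl]phenyl trifluoromethanesulfonate F5. Mitsunobu cyclisation (PPh3, DIAD) with inversion at the carbinol carbon closes the furan; the two inversions should give the trans-dihydrobenzofuran 15.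

2. Step 15 (Proposed new method). The same loss of aryne may occur, and the ortho-chloro aryl anion may expel chloride before the ring closes. Fallback with known reactions, setting out from 19 and coming back at 28: 19 is epoxidised with the enantiomeric Shi ketone to the diastereomeric (2S,3S)-oxirane F6. A Friedel–Crafts alkylation of 5-chlororesorcinol in HFIP, at its position between hydroxyl and chlorine, opens F6 with inversion at the carbon bearing the benzofuranyl group and gives 4-[(1R,2S)-2-(2-chloro-4,6-dihydroxyphenyl)-2-{(2S,3S)-3-(3,5-dimethoxyphenyl)-4-methoxy-2-[4-(trifluoromethanesulfonyloxy)phenyl]-2,3-dihydro-1-benzofuran-6-yl}-1-hydroxyethyl]phenyl trifluoromethanesulfonate F7. Mitsunobu cyclisation of the ortho hydroxyl, with inversion at the carbinol carbon, gives the 6-hydroxy analogue of 28, F8. O-Methylation (MeI, K2CO3, acetone) gives 28.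

3. Step 18. The ring may close at the wrong ortho carbon of ring A (C5 instead of C7), or the cation may be captured from the wrong face. Fallback, setting out from 33 and coming back at 35: the six methyl ethers of 33 are cleaved first with BBr3 to the hexaphenol bis(triflate) stilbene F9. The ring is then closed at the polyphenol stage with HCl in MeOH, the biomimetic conversion known for ε-viniferin-type stilbenes. There the free C4 hydroxyl of ring A directs the cation para, to C7, while the triflates still keep both dihydrofurans closed; the product is 35.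

Further compounds
F1 | step 7 | 2-[3-methoxy-5-(methoxymethoxy)phenyl]-1,3-dioxolane | COCOc1cc(OC)cc(c1)C1OCCO1
F2 | step 7 | [4-(1,3-dioxolan-2-yl)-2-methoxy-6-(methoxymethoxy)phenyl]lithium | COCOc1cc(cc(OC)c1[Li])C1OCCO1
F3 | step 7 | 4-[(2S,3S)-3-(3,5-dimethoxyphenyl)oxiran-2-yl]phenyl trifluoromethanesulfonate | FC(F)(F)S(=O)(=O)Oc1ccc([C@@H]2O[C@H]2c2cc(OC)cc(OC)c2)cc1
F4 | step 7 | 4-[(1R,2S)-2-(3,5-dimethoxyphenyl)-2-[4-(1,3-dioxolan-2-yl)-2-methoxy-6-(methoxymethoxy)phenyl]-1-hydroxyethyl]phenyl trifluoromethanesulfonate | FC(F)(F)S(=O)(=O)Oc1ccc([C@H](O)[C@@H](c2cc(OC)cc(OC)c2)c2c(OC)cc(cc2OCOC)C2OCCO2)cc1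
F5 | step 7 | 4-[(1R,2S)-2-(3,5-dimethoxyphenyl)-2-(4-formyl-2-hydroxy-6-methoxyphenyl)-1-hydroxyethyl]phenyl trifluoromethanesulfonate | FC(F)(F)S(=O)(=O)Oc1ccc([C@H](O)[C@@H](c2cc(OC)cc(OC)c2)c2c(OC)cc(C=O)cc2O)cc1
F6 | step 15 | 4-[(2S,3S)-3-{(2S,3S)-3-(3,5-dimethoxyphenyl)-4-methoxy-2-[4-(trifluoromethanesulfonyloxy)phenyl]-2,3-dihydro-1-benzofuran-6-yl}oxiran-2-yl]phenyl trifluoromethanesulfonate | FC(F)(F)S(=O)(=O)Oc1ccc([C@H]2Oc3cc(cc(OC)c3[C@@H]2c2cc(OC)cc(OC)c2)[C@@H]2O[C@H]2c2ccc(OS(=O)(=O)C(F)(F)F)cc2)cc1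
F7 | step 15 | 4-[(1R,2S)-2-(2-chloro-4,6-dihydroxyphenyl)-2-{(2S,3S)-3-(3,5-dimethoxyphenyl)-4-methoxy-2-[4-(trifluoromethanesulfonyloxy)phenyl]-2,3-dihydro-1-benzofuran-6-yl}-1-hydroxyethyl]phenyl trifluoromethanesulfonate | FC(F)(F)S(=O)(=O)Oc1ccc([C@H]2Oc3cc(cc(OC)c3[C@@H]2c2cc(OC)cc(OC)c2)[C@@H](c2c(O)cc(O)cc2Cl)[C@@H](O)c2ccc(OS(=O)(=O)C(F)(F)F)cc2)cc1
F8 | step 15 | 4-[(2S,3S)-4-chloro-3-{(2S,3S)-3-(3,5-dimethoxyphenyl)-4-methoxy-2-[4-(trifluoromethanesulfonyloxy)phenyl]-2,3-dihydro-1-benzofuran-6-yl}-6-hydroxy-2,3-dihydro-1-benzofuran-2-yl]phenyl trifluoromethanesulfonate | FC(F)(F)S(=O)(=O)Oc1ccc([C@H]2Oc3cc(cc(OC)c3[C@@H]2c2cc(OC)cc(OC)c2)[C@H]2c3c(cc(O)cc3O[C@@H]2c2ccc(OS(=O)(=O)C(F)(F)F)cc2)Cl)cc1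
F9 | step 18 | hexaphenol bis(triflate) stilbene (33 with its six methyl ethers cleaved) | FC(F)(F)S(=O)(=O)Oc1ccc([C@H]2Oc3cc(cc(O)c3[C@@H]2c2cc(O)cc(O)c2)[C@H]2c3c(cc(O)cc3O[C@@H]2c2ccc(OS(=O)(=O)C(F)(F)F)cc2)/C=C/c2ccc(O)cc2O)cc1
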